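**Retrosynthetic overview**
1. Target (3R)-8-hydroxy-6-methoxy-3-(6-oxoundecyl)isochroman-1-one ⇒ chelation-controlled 8-O-demethylation of its 6,8-dimethoxy ether; the keto chain ⇒ cross-metathesis of a pent-4-enyl side chain with oct-1-en-3-one, then hydrogenation.
2. Benzene ring (formed first) ⇒ Diels–Alder cycloaddition of 1,3-dimethoxycyclohexa-1,3-diene to a 5-hydroxy-2-ynoate, then retro-Diels–Alder loss of ethylene (Alder–Rickert).
3. Lactone ring (formed second, same operation) ⇒ closure of the resulting 2-(2-hydroxyalkyl)benzoate.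
4. Hydroxy-ynoate ⇒ lithiated ethyl propiolate + (R)-2-(pent-4-enyl)oxirane ⇒ (R)-epichlorohydrin + but-3-enylmagnesium bromide; the only stereocentre is bought and never reacts.

Assumption: the target is (R) at C3 as read from the SMILES, and (R)-epichlorohydrin, but-3-en-1-ylmagnesium bromide (0.5 M in THF), ethyl propiolate, 1,5-dimethoxycyclohexa-1,4-diene and oct-1-en-3-one are bought.

**Step 1**
Reactants: 1 (R)-epichlorohydrin; 2 but-3-en-1-ylmagnesium bromide
Product: 4 (R)-2-(pent-4-en-1-yl)oxirane, via (R)-1-chlorohept-6-en-2-ol 3 (not isolated)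
Conditions: 2 (1.2 equiv), CuI (10 mol%), THF, −40 → −20 °C, 2 h; then 5 M aq NaOH added to the same flask, 0 °C → rt, 4 h; distil
Reagents that add atoms: none
Why: CuI-catalysed Grignard opening (SN2 at the unsubstituted epoxide carbon) gives the chlorohydrin alkoxide, which NaOH closes by intramolecular Williamson displacement of chloride; neither event touches the bought stereocentre, so (R) is carried into 4.

**Step 2**
Reactants: 4 (R)-2-(pent-4-en-1-yl)oxirane; 5 ethyl propiolate
Product: 7 ethyl (R)-5-hydroxydec-9-en-2-ynoate, via ethyl 3-lithiopropiolate 6 (not isolated)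
Conditions: 5 (1.6 equiv), n-BuLi (1.6 equiv), THF, −78 °C, 20 min; BF3·OEt2 (1.6 equiv); then 4, −78 °C, 2 h; sat. aq NH4Cl at −78 °C
Reagents that add atoms: none
Why: Yamaguchi–Hirao alkynylation, in which the BF3-activated epoxide is opened by the lithium acetylide at its terminal CH2 (SN2), so the carbinol carbon keeps its (R) configuration and the ester survives at −78 °C.

**Step 3**
Reactants: 7 ethyl (R)-5-hydroxydec-9-en-2-ynoate; 8 1,5-dimethoxycyclohexa-1,4-diene
Product: 12 (R)-6,8-dimethoxy-3-(pent-4-en-1-yl)isochroman-1-one, via 1,3-dimethoxycyclohexa-1,3-diene 9 (not isolated), via bicyclo[2.2.2]octadiene cycloadduct 10 (not isolated), via ethyl 2-[(R)-2-hydroxyhept-6-en-1-yl]-4,6-dimethoxybenzoate 11 (not isolated)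
Conditions: 8 (3 equiv), dichloromaleic anhydride (2 mol%), neat, sealed tube, Ar, 185 °C, 36 h; strip volatiles; then p-TsOH·H2O (10 mol%), toluene, 80 °C, 2 h
Reagents that add atoms: none
Why: Alder–Rickert sequence, in which 8 conjugates to 9, the unsubstituted diene terminus adds to the β-carbon of the ynoate in a regioselective Diels–Alder cycloaddition (ester next to the bridgehead OMe), retro-Diels–Alder loss of ethylene aromatises 10 to the benzoate 11, and acid-catalysed transesterification closes the δ-lactone through the hydroxyl oxygen with retention at the stereocentre.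

**Step 4**
Reactants: 12 (R)-6,8-dimethoxy-3-(pent-4-en-1-yl)isochroman-1-one; 13 oct-1-en-3-one
Product: 15 (R)-6,8-dimethoxy-3-(6-oxoundecyl)isochroman-1-one, via (R,E)-6,8-dimethoxy-3-(6-oxoundec-4-en-1-yl)isochroman-1-one 14 (not isolated)
Conditions: 13 (3 equiv), second-generation Grubbs catalyst (3 mol%), CH2Cl2, 40 °C, 12 h; then EtOAc, Pd/C (10 wt%), H2 (1 atm), rt, 6 h
Reagents that add atoms: none
Why: Olefin cross-metathesis of a terminal alkene with an electron-poor enone is selective for the E cross product, and Pd/C then saturates only the conjugated C=C (ketone, lactone and arene are untouched); no stereocentre is involved.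

**Step 5**
Reactants: 15 (R)-6,8-dimethoxy-3-(6-oxoundecyl)isochroman-1-one
Product: 17 (R)-8-hydroxy-6-methoxy-3-(6-oxoundecyl)isochroman-1-one, via (R)-8-(dichloroboryloxy)-6-methoxy-3-(6-oxoundecyl)isochroman-1-one 16 (not isolated)
Conditions: BCl3 (1 M in CH2Cl2, 2.5 equiv), CH2Cl2, −78 → 0 °C, 1 h; aq NaHCO3
Reagents that add atoms: none
Why: Chelation-controlled ether cleavage, in which BCl3 bridges the lactone carbonyl and the peri 8-OMe oxygen so chloride removes only that methyl group, leaving the 6-OMe, the ketone and the (R)-C3–O bond intact.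

**Compound list**
1 | (R)-epichlorohydrin | ClC[C@H]1CO1 | starting material
2 | but-3-en-1-ylmagnesium bromide | C=CCC[Mg]Br | starting material
3 | (R)-1-chlorohept-6-en-2-ol (present as its magnesium alkoxide) | ClC[C@H](O)CCCC=C | intermediate
4 | (R)-2-(pent-4-en-1-yl)oxirane | C=CCCC[C@@H]1CO1 | intermediate
5 | ethyl propiolate | C#CC(=O)OCC | starting material
6 | ethyl 3-lithiopropiolate | [Li]C#CC(=O)OCC | intermediate
7 | ethyl (R)-5-hydroxydec-9-en-2-ynoate | C=CCCC[C@@H](O)CC#CC(=O)OCC | intermediate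
8 | 1,5-dimethoxycyclohexa-1,4-diene | COC1=CCC=C(OC)C1 | starting material
9 | 1,3-dimethoxycyclohexa-1,3-diene | COC1=CC(OC)=CCC1 | intermediate
10 | ethyl 3-[(R)-2-hydroxyhept-6-en-1-yl]-1,5-dimethoxybicyclo[2.2.2]octa-2,5-diene-2-carboxylate (both bridgehead diastereomers) | COC1=CC2(OC)CCC1C(C[C@H](O)CCCC=C)=C2C(=O)OCC | intermediate
11 | ethyl 2-[(R)-2-hydroxyhept-6-en-1-yl]-4,6-dimethoxybenzoate | CCOC(=O)c1c(OC)cc(OC)cc1C[C@H](O)CCCC=C | intermediate
12 | (R)-6,8-dimethoxy-3-(pent-4-en-1-yl)isochroman-1-one | C=CCCC[C@@H]1Cc2cc(OC)cc(OC)c2C(=O)O1 | intermediate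
13 | oct-1-en-3-one | C=CC(=O)CCCCC | starting material
14 | (R,E)-6,8-dimethoxy-3-(6-oxoundec-4-en-1-yl)isochroman-1-one | CCCCCC(=O)/C=C/CCC[C@@H]1Cc2cc(OC)cc(OC)c2C(=O)O1 | intermediate
15 | (R)-6,8-dimethoxy-3-(6-oxoundecyl)isochroman-1-one | CCCCCC(=O)CCCCC[C@@H]1Cc2cc(OC)cc(OC)c2C(=O)O1 | intermediate
16 | (R)-8-(dichloroboryloxy)-6-methoxy-3-(6-oxoundecyl)isochroman-1-one | CCCCCC(=O)CCCCC[C@@H]1Cc2cc(OC)cc(OB(Cl)Cl)c2C(=O)O1 | intermediate
17 | (R)-8-hydroxy-6-methoxy-3-(6-oxoundecyl)isochroman-1-one | CCCCCC(=O)CCCCC[C@@H]1Cc2cc(OC)cc(O)c2C(=O)O1 | target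

**Totals**
Total step count: 5. Longest linear sequence: 5 steps (1 → 4 → 7 → 12 → 15 → 17).

**Steps most likely to fail**

Step 3 (cycloaddition/aromatisation). Risks are the 185 °C needed for a β-alkyl ynoate, the free hydroxyl next to enol ethers, and the in-flask conjugation of 8. The fallback sets out from 7 and comes back at 12.
- Dimedone is bis-silylated (TMSOTf, Et3N, Et2O, 0 °C → rt) to 5,5-dimethyl-1,3-bis(trimethylsilyloxy)cyclohexa-1,3-diene F1, a more electron-rich diene.
- Heating 7 in neat F1 at 140 °C gives ethyl 3-[(R)-2-hydroxyhept-6-en-1-yl]-8,8-dimethyl-1,5-bis(trimethylsilyloxy)bicyclo[2.2.2]octa-2,5-diene-2-carboxylate F2.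
- F2 loses 2-methylpropene by retro-Diels–Alder reaction, more easily than ethylene is lost, to give ethyl 2-[(R)-2-hydroxyhept-6-en-1-yl]-4,6-bis(trimethylsilyloxy)benzoate F3.
- HCl in MeOH (rt → 50 °C) removes both silyl groups and closes the lactone to (R)-6,8-dihydroxy-3-(pent-4-en-1-yl)isochroman-1-one F4.
- Excess MeI, K2CO3, DMF, 50 °C methylates both phenols and returns 12.

Step 4 (cross-metathesis/hydrogenation in one flask). Risks are homodimerisation of 12, sluggish turnover with the enone, and Ru residues disturbing the hydrogenation. The fallback sets out from 12 and comes back at 14.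
- Lemieux–Johnson cleavage (OsO4 2 mol%, NaIO4, 2,6-lutidine, dioxane/H2O, rt) runs through (3R)-3-(4,5-dihydroxypentyl)-6,8-dimethoxyisochroman-1-one F5 to 4-[(R)-6,8-dimethoxy-1-oxoisochroman-3-yl]butanal F6.
- Horner–Wadsworth–Emmons olefination of F6 with bought dimethyl (2-oxoheptyl)phosphonate (LiCl, DBU, MeCN, rt) gives the E-enone 14.
- 14 is hydrogenated (H2, Pd/C, EtOAc) to 15 as in the second half of step 4.

Step 5 (selective demethylation). Risks are incomplete reaction or partial loss of the 6-OMe once excess BCl3 is needed to saturate the ketone and lactone oxygens. The fallback sets out from 15 and comes back at 17.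
- BBr3 (4 equiv), CH2Cl2, −78 °C → rt removes both methyl groups to give (R)-6,8-dihydroxy-3-(6-oxoundecyl)isochroman-1-one F7.
- MeI (1.05 equiv), K2CO3, acetone, rt then methylates only the 6-OH, because the 8-OH is held in a hydrogen bond to the lactone carbonyl, giving 17.

**Further compounds**
F1 | step 3 | 5,5-dimethyl-1,3-bis(trimethylsilyloxy)cyclohexa-1,3-diene | C[Si](C)(C)OC1=CC(O[Si](C)(C)C)=CC(C)(C)C1
F2 | step 3 | ethyl 3-[(R)-2-hydroxyhept-6-en-1-yl]-8,8-dimethyl-1,5-bis(trimethylsilyloxy)bicyclo[2.2.2]octa-2,5-diene-2-carboxylate | C[Si](C)(C)OC1=CC2(O[Si](C)(C)C)CC(C)(C)C1C(C[C@H](O)CCCC=C)=C2C(=O)OCC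
F3 | step 3 | ethyl 2-[(R)-2-hydroxyhept-6-en-1-yl]-4,6-bis(trimethylsilyloxy)benzoate | CCOC(=O)c1c(O[Si](C)(C)C)cc(O[Si](C)(C)C)cc1C[C@H](O)CCCC=C
F4 | step 3 | (R)-6,8-dihydroxy-3-(pent-4-en-1-yl)isochroman-1-one | C=CCCC[C@@H]1Cc2cc(O)cc(O)c2C(=O)O1
F5 | step 4 | (3R)-3-(4,5-dihydroxypentyl)-6,8-dimethoxyisochroman-1-one | OCC(O)CCC[C@@H]1Cc2cc(OC)cc(OC)c2C(=O)O1
F6 | step 4 | 4-[(R)-6,8-dimethoxy-1-oxoisochroman-3-yl]butanal | O=CCCC[C@@H]1Cc2cc(OC)cc(OC)c2C(=O)O1
F7 | step 5 | (R)-6,8-dihydroxy-3-(6-oxoundecyl)isochroman-1-one | CCCCCC(=O)CCCCC[C@@H]1Cc2cc(O)cc(O)c2C(=O)O1
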